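## The problem

(−)-Cubebininolide 11 is a γ-butyrolactone (ring atoms O1, C2(=O), C3, C4, C5) with one 3,4,5-trimethoxybenzyl group on C3 and one on C4, trans to each other, in the (3R,4R) configuration. The chain is short, four lactone carbons and two identical ArCH2 arms, so the task is to place two vicinal stereocentres in the right absolute sense and to attach two arenes. C3 is α to the lactone carbonyl and can epimerise; because trans is the stable arrangement, C4 can correct C3, but nothing can correct C4. In the open-chain, twofold-symmetric precursors both centres are α to carbonyl groups, so base, heat and anhydride- or imide-type intermediates must be avoided, since one epimerisation there leads into the meso series. The six aryl methyl ethers exclude boron tribromide-type Lewis acids and hot hydrohalic acids, and the electron-rich rings exclude strongly electrophilic oxidants. Each benzylic CH2 is bonded to an arene carbon that is meta to two methoxy groups and para to the third. Electrophilic substitution of 1,2,3-trimethoxybenzene does not reach that position, so the arene has to arrive with its pattern set, for instance as an aryl iodide. Two features open a direct solution. Lactone 11 is the mono-oxidised form of a twofold-symmetric 1,4-diol, so C2 and C5 never need to be told apart. And the two benzylic carbons, without their arenes, are the methyl groups of (2R,3R)-2,3-dimethylsuccinic acid 1, each β to a carboxyl carbon that can carry a directing group.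

## Retrosynthesis

**Lactone carbonyl to carbinol.** The first cut is an oxidation-level change at C2 of 11. The lactone is read as the product of oxidising one primary alcohol of (2R,3R)-2,3-bis(3,4,5-trimethoxybenzyl)butane-1,4-diol 9, by way of lactol 10. The neighbouring option, hydride reduction of one carbonyl of the trans-anhydride of the diacid, is equally symmetric but passes through an anhydride with acidic α-hydrogens; diol 9 has no enolisable position. Because 9 has a twofold axis, the forward oxidation must choose alcohol over arene but faces no regiochemical question.

**Carbinol carbons to activated amides.** The two CH2OH carbons of 9 are traced to the acyl carbons of bis(N-Boc) anilide 8, and the N–Boc bonds of 8 are then cut to give the bis-anilide 7. Direct hydrolysis of the two hindered anilides would need hot acid or base, which endangers the α-centres and the ethers. N-Acylation with Boc turns each amide into an acyl donor that a borohydride cleaves at room temperature. The forward steps must remove a deliberately robust directing group without epimerisation.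

**Aryl–CH2 bonds (key disconnection).** Both bonds between the benzylic carbons and the arenes of 7 are cut. This gives (2R,3R)-2,3-dimethyl-N1,N4-bis[2-(methylthio)phenyl]succinamide 4 and two molecules of 5-iodo-1,2,3-trimethoxybenzene 5. Cutting the CH–CH2 bonds instead would require two stereocontrolled enolate benzylations, and cutting the central CH–CH bond a stereocontrolled dimerisation. The cut at the arene leaves both stereocentres untouched inside a six-carbon fragment whose configuration is bought, and it delivers each ring with its three methoxy groups in place. The precursor is a simple dimethylsuccinamide plus a catalogue iodide. The forward reaction must arylate two methyl groups in turn, through mono-arylated bisamide 6, in preference to the methine C–H bonds and the new benzylic CH2 groups, without disturbing the α-carbons.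

**Amide C–N bonds.** Bisamide 4 is disconnected at both amide bonds to (2R,3R)-2,3-dimethylsuccinyl dichloride 2 and 2-(methylthio)aniline 3, and 2 goes back to acid 1. Amine 3 is preferred to the more strongly activating quinoline-type amines because its palladacycles form readily from methyl groups and only reluctantly from methylene groups, which is the selectivity the key step needs. The forward acylation must avoid the ketene pathway and closure to a five-membered anhydride or imide.

## Roads not taken

**Alternative 1:** thiocarbonyl ylide cycloaddition. The cut falls on the two bonds joining C3 and C4 to their benzylic carbons. Bis[(3,4,5-trimethoxyphenyl)(trimethylsilyl)methyl] sulfoxide A1 would lose its silyl groups on heating and release a 1,3-diaryl thiocarbonyl ylide, which adds to di-(−)-menthyl fumarate A2 to give thiolane A3. Desulfurisation over Raney Ni then removes sulfur and, with it, the two stereocentres next to it; the desulfurised diester would be reduced to 9.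

- Merits: it is convergent, makes both benzylic C–C bonds at once, and transmits the E geometry of A2 into the trans relation by suprafacial addition. The chirality comes from inexpensive menthol.
- Weak points: two conformationally mobile menthyl esters give only modest facial bias in an uncatalysed dipolar addition, and the Lewis acids that usually rigidify such esters fit poorly with thermal ylide generation. A1 needs a multistep preparation (two benzylic silylations and an S-oxidation). Two stereocentres are made only to be destroyed, the desulfurisation is stoichiometric in nickel, and hindered menthyl esters remain to be removed. The count is about eight to nine steps.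
- Comparison: this road is better in not depending on an enantiopure C6 diacid and in needing no silver. The chosen plan sets against it that it has no stereo-inducing step whose selectivity could fall short, and that it is about three steps shorter.

**Alternative 2:** cyclopropane opening and enolate benzylation. The cut falls on the aryl–CH2 bond of the C4 arm and on the C3–CH2 bond of the C3 arm. Methyl (1S,5R)-2-oxo-3-oxabicyclo[3.1.0]hexane-1-carboxylate A4 would be opened at its cyclopropane CH2 by 3,4,5-trimethoxyphenylmagnesium bromide A5 with catalytic CuI. The released malonate-type enolate would be trapped with 3,4,5-trimethoxybenzyl bromide A6 to give A7, and demethoxycarbonylation with equilibration at C3 would lead to 11.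

- Merits: C4 comes from an inexpensive enantiopure epoxide building block, the lactone is at the right oxidation level from the start, and homoconjugate opening of such activated cyclopropanes by aryl copper reagents is established.
- Weak points: a stabilised magnesium enolate is a sluggish partner for a labile, electron-rich benzylic bromide in the same pot. A quaternary centre is built and then dismantled under hot halide conditions. C3 is finally set by protonation and relies on equilibration to trans. The two identical arms are installed by two unrelated reactions, so the symmetry of the target is not used.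
- Comparison: in length this road is the better one, about three steps against six. The chosen plan sets against that a single reaction type for both arms and stereocentres that are never formed or re-formed on the way.

**Alternative 3:** syn bis(methoxycarbonylation). The cut falls on C2–C3 and C4–C5, both carboxyl-level carbons being added to an alkene. (E)-1,4-Bis(3,4,5-trimethoxyphenyl)but-2-ene A8 would take up two methoxycarbonyl groups in a syn sense under Pd(O2CCF3)2, a chiral bis(oxazoline) ligand and a quinone reoxidant, giving dimethyl (2R,3R)-2,3-bis(3,4,5-trimethoxybenzyl)succinate A9. A9 would be reduced to 9.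

- Merits: both stereocentres and both carboxyl carbons are created in one catalytic asymmetric step from an achiral, symmetric alkene, and syn addition to the E isomer gives the chiral diastereomer stereospecifically.
- Weak points: enantioselective bis(alkoxycarbonylation) works best on terminal and aryl-conjugated alkenes, and internal 1,2-dialkyl alkenes are its slowest and least selective substrates. Each alkene carbon of A8 bears a CH2 that is both allylic and benzylic, so β-hydride elimination with migration into conjugation and allylic oxidation compete. Any Z isomer in A8 becomes meso diester.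
- Comparison: if it worked it would be shorter (about four steps) and the only road that generates the chirality catalytically, and in both respects it would be better. The chosen plan sets against that a key step that creates no stereocentre, so no enantioselectivity has to be achieved, and a reactivity pattern within established scope.

Key step: step 3

Assumption: acid 1 is bought as the single (2R,3R) enantiomer; its optical purity fixes that of 11, since no step of the route can raise it.

## Route

Step 1
Reactants: 1 (2R,3R)-2,3-dimethylsuccinic acid
Product: 2 (2R,3R)-2,3-dimethylsuccinyl dichloride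
Conditions: (COCl)2 (3 equiv), DMF (cat.), CH2Cl2, 0 °C → rt; evaporate, use crude
Reagents that add atoms: oxalyl chloride, ClC(=O)C(=O)Cl
Why: Acid chloride formation through the Vilsmeier-type chloroiminium species from (COCl)2 and DMF. No base is present and the temperature is low, so the α-stereocentres should not epimerise.

Step 2
Reactants: 2 (2R,3R)-2,3-dimethylsuccinyl dichloride; 3 2-(methylthio)aniline
Product: 4 (2R,3R)-2,3-dimethyl-N1,N4-bis[2-(methylthio)phenyl]succinamide
Conditions: 3 (2.4 equiv), pyridine (4 equiv), CH2Cl2, 0 °C → rt; 2 added slowly to the amine
Reagents that add atoms: none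
Why: N-Acylation of an aniline by an acid chloride (Schotten–Baumann type). Inverse addition keeps free aniline in excess at each acyl chloride, which disfavours closure to the imide, and pyridine is too weak a base to open the ketene pathway that would scramble the α-centres.

Step 3
Reactants: 4 (2R,3R)-2,3-dimethyl-N1,N4-bis[2-(methylthio)phenyl]succinamide; 5 5-iodo-1,2,3-trimethoxybenzene (two equivalents react)
Product: 7 (2R,3R)-N1,N4-bis[2-(methylthio)phenyl]-2,3-bis(3,4,5-trimethoxybenzyl)succinamide, via mono-arylated bisamide 6 (not isolated)
Conditions: Pd(OAc)2 (20 mol %), AgOAc (4.4 equiv), 5 (5 equiv), t-AmOH, 110 °C, sealed tube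
Reagents that add atoms: none
Why: Each amide binds divalent palladium through its deprotonated nitrogen and the thioether sulfur, and acetate-assisted concerted metalation–deprotonation of the methyl group on the adjacent carbon gives a five-membered palladacycle. Oxidative addition of 5 leads to tetravalent palladium, C–C reductive elimination forms the aryl–CH2 bond, and AgOAc removes iodide as AgI and returns acetate; the cycle then repeats at the second amide, starting from 6. The closest known reaction type is the palladium-catalysed β-methyl C–H arylation of aliphatic carboxamides bearing a bidentate anilide auxiliary with aryl iodides, which accepts α-branched amides and electron-rich iodides. No ring closes and no stereocentre is created; the two α-carbons take no part in bond formation and should stay (R,R), because each amide is held as a palladium amidate and not as an enolisable acyl species. The step needs site selectivity for primary C–H over the tertiary C–H of the neighbouring methine and over the new benzylic CH2, and the 2-(methylthio)anilide supplies it, since its palladacycles form readily from methyl groups and only sluggishly from methylene or methine positions. If one amide should reach the more distant methyl group through a six-membered palladacycle, the result is the same, because both methyl groups are to be arylated. The arene enters with its three methoxy groups already placed, so no regiochemical question arises on the ring.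

Step 4
Reactants: 7 (2R,3R)-N1,N4-bis[2-(methylthio)phenyl]-2,3-bis(3,4,5-trimethoxybenzyl)succinamide
Product: 8 di-tert-butyl N,N'-[(2R,3R)-2,3-bis(3,4,5-trimethoxybenzyl)succinyl]bis{[2-(methylthio)phenyl]carbamate} (each amide nitrogen carries a Boc group)
Conditions: Boc2O (6 equiv), DMAP (2 equiv), MeCN, 50 °C
Reagents that add atoms: di-tert-butyl dicarbonate, CC(C)(C)OC(=O)OC(=O)OC(C)(C)C
Why: DMAP-catalysed N-tert-butoxycarbonylation of secondary anilides, which converts each resonance-stabilised amide into a twisted N-acyl carbamate that can be cleaved under mild conditions. DMAP is too weak a base to enolise the product, so the α-centres are kept.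

Step 5
Reactants: 8 di-tert-butyl N,N'-[(2R,3R)-2,3-bis(3,4,5-trimethoxybenzyl)succinyl]bis{[2-(methylthio)phenyl]carbamate}
Product: 9 (2R,3R)-2,3-bis(3,4,5-trimethoxybenzyl)butane-1,4-diol
Conditions: LiBH4 (6 equiv), THF, 0 °C → rt; aqueous work-up
Reagents that add atoms: none
Why: Reductive cleavage of an N-acyl carbamate: hydride adds to the ketone-like acyl carbonyl, the tetrahedral intermediate expels the carbamate anion, and the aldehyde is reduced on to the alcohol. Any lactone formed in passing, by attack of the first alkoxide on the second activated amide, is also reduced by LiBH4 to 9, so all paths converge; no enolisable carbonyl remains afterwards.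

Step 6
Reactants: 9 (2R,3R)-2,3-bis(3,4,5-trimethoxybenzyl)butane-1,4-diol
Product: 11 (−)-cubebininolide [(3R,4R)-3,4-bis(3,4,5-trimethoxybenzyl)oxolan-2-one], via lactol 10 (not isolated)
Conditions: TEMPO (20 mol %), PhI(OAc)2 (2.5 equiv), CH2Cl2, rt
Reagents that add atoms: none
Why: Oxoammonium-mediated oxidative lactonisation of a 1,4-diol: one primary alcohol is oxidised to the aldehyde, which closes to lactol 10 and is oxidised again to the lactone. The twofold axis of 9 exchanges the two hydroxyl groups, so either gives 11; methyl aryl ethers are inert to this oxidant at room temperature and the trans arrangement at C3/C4 is the stable one.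

## Compound list

1 | (2R,3R)-2,3-dimethylsuccinic acid | C[C@@H](C(=O)O)[C@@H](C)C(=O)O | starting material
2 | (2R,3R)-2,3-dimethylsuccinyl dichloride | C[C@@H](C(=O)Cl)[C@@H](C)C(=O)Cl | intermediate
3 | 2-(methylthio)aniline | CSc1ccccc1N | starting material
4 | (2R,3R)-2,3-dimethyl-N1,N4-bis[2-(methylthio)phenyl]succinamide | C[C@@H](C(=O)Nc1ccccc1SC)[C@@H](C)C(=O)Nc1ccccc1SC | intermediate
5 | 5-iodo-1,2,3-trimethoxybenzene | COc1cc(I)cc(OC)c1OC | starting material
6 | mono-arylated bisamide (not isolated): (2R,3R)-2-methyl-N1,N4-bis[2-(methylthio)phenyl]-3-(3,4,5-trimethoxybenzyl)succinamide | C[C@@H](C(=O)Nc1ccccc1SC)[C@@H](Cc1cc(OC)c(OC)c(OC)c1)C(=O)Nc1ccccc1SC | intermediate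
7 | (2R,3R)-N1,N4-bis[2-(methylthio)phenyl]-2,3-bis(3,4,5-trimethoxybenzyl)succinamide | COc1cc(C[C@@H](C(=O)Nc2ccccc2SC)[C@@H](Cc2cc(OC)c(OC)c(OC)c2)C(=O)Nc2ccccc2SC)cc(OC)c1OC | intermediate
8 | di-tert-butyl N,N'-[(2R,3R)-2,3-bis(3,4,5-trimethoxybenzyl)succinyl]bis{[2-(methylthio)phenyl]carbamate} | COc1cc(C[C@@H](C(=O)N(C(=O)OC(C)(C)C)c2ccccc2SC)[C@@H](Cc2cc(OC)c(OC)c(OC)c2)C(=O)N(C(=O)OC(C)(C)C)c2ccccc2SC)cc(OC)c1OC | intermediate
9 | (2R,3R)-2,3-bis(3,4,5-trimethoxybenzyl)butane-1,4-diol | COc1cc(C[C@@H](CO)[C@@H](Cc2cc(OC)c(OC)c(OC)c2)CO)cc(OC)c1OC | intermediate
10 | lactol (not isolated): (3R,4R)-3,4-bis(3,4,5-trimethoxybenzyl)oxolan-2-ol, both anomers | COc1cc(C[C@H]2COC(O)[C@@H]2Cc2cc(OC)c(OC)c(OC)c2)cc(OC)c1OC | intermediate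
11 | (−)-cubebininolide, (3R,4R)-3,4-bis(3,4,5-trimethoxybenzyl)oxolan-2-one | COc1cc(C[C@H]2COC(=O)[C@@H]2Cc2cc(OC)c(OC)c(OC)c2)cc(OC)c1OC | target

## Step count and risks

Total: 6 steps. Longest linear sequence: 6 steps (1 → 2 → 4 → 7 → 8 → 9 → 11); iodide 5 and amine 3 are bought.

**Step 3 (key step).** The most likely failure is arrest after the first arylation or loss of catalyst activity. The substrate, and still more the half-arylated stage, offers two N,S-chelating arms that can hold one divalent palladium as a bis(amidate) and keep it out of the cycle. A second risk is erosion of configuration at the amide α-carbons at 110 °C, which would show as meso material. The fallback gives up the aryl–CH2 cut and makes the central CH–CH bond by auxiliary-controlled oxidative enolate homocoupling. It sets out from 5 and returns at 9.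
- Iodide 5 is coupled with acrylic acid in a Heck reaction (Pd(OAc)2, Et3N, MeCN, 80 °C) to (E)-3-(3,4,5-trimethoxyphenyl)acrylic acid F1.
- Hydrogenation (H2, Pd/C, EtOAc) gives 3-(3,4,5-trimethoxyphenyl)propanoic acid F2.
- Acylation of (S)-4-isopropyloxazolidin-2-one (pivaloyl chloride, Et3N, LiCl, THF) gives (S)-4-isopropyl-3-[3-(3,4,5-trimethoxyphenyl)propanoyl]oxazolidin-2-one F3.
- The lithium enolate of F3 (LDA, THF, −78 °C) is dimerised oxidatively with TiCl4 to (4S,4'S)-3,3'-[(2R,3R)-2,3-bis(3,4,5-trimethoxybenzyl)succinyl]bis(4-isopropyloxazolidin-2-one) F4, each enolate reacting on the face away from its isopropyl group.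
- LiBH4 in THF reduces both imides of F4 to diol 9, and step 6 follows.

**Step 1.** The most likely failure is diversion of the half-activated diacid into the five-membered cyclic anhydride instead of clean twofold chloride formation, which in step 2 would lead to amic acid and imide. The fallback replaces acyl chloride chemistry by ester aminolysis. It sets out from 1 and returns at 4. Acid 1 is esterified (MeOH, H2SO4 cat., reflux) to dimethyl (2R,3R)-2,3-dimethylsuccinate F5. F5 is then heated with the dimethylaluminium amide prepared from AlMe3 and 3 (toluene, 80 °C, Weinreb-type aminolysis) to give 4.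

**Step 4.** The most likely failure is incomplete acylation at the hindered, ortho-substituted anilide nitrogen. Alternatively the half-activated stage may close to an N-aryl succinimide, by attack of the remaining anilide nitrogen on the activated acyl group. The fallback avoids N-activation. It sets out from 7 and returns at 9. Lewis-acid methanolysis (BF3·OEt2, MeOH, 100 °C, sealed vessel) gives dimethyl (2R,3R)-2,3-bis(3,4,5-trimethoxybenzyl)succinate F6, identical with A9, and releases amine 3 for reuse. LiAlH4 in THF at 0 °C then reduces F6 to 9.

**Step 5.** The most likely failure is hydride attack at the carbamate carbonyl instead of the acyl carbonyl, which returns the anilide, or arrest at a hydroxy-amide or lactol stage. The fallback separates cleavage from reduction. It sets out from 8 and returns at 9. Acyl-selective hydrolysis with LiOH/H2O2 (THF/H2O, 0 °C) gives (2R,3R)-2,3-bis(3,4,5-trimethoxybenzyl)succinic acid F7. BH3·SMe2 in THF then reduces F7 to 9 without exposing the α-centres to base.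

**Step 6.** The most likely failure is oxidation spreading to the electron-rich rings or their benzylic positions, or arrest at the lactol. The fallback reaches the lactone by reduction instead of oxidation. It sets out from 8 and returns at 11. Hydrolysis as above gives diacid F7. Cold dehydration (DCC, CH2Cl2, 0 °C, chosen to avoid the epimerisation that hot acetic anhydride can cause) gives (3R,4R)-3,4-bis(3,4,5-trimethoxybenzyl)oxolane-2,5-dione F8. NaBH4 (THF, 0 °C, acidic work-up) reduces either of its equivalent carbonyl groups and gives 11.

## Further compounds

F1 | step 3 | (E)-3-(3,4,5-trimethoxyphenyl)acrylic acid | COc1cc(/C=C/C(=O)O)cc(OC)c1OC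
F2 | step 3 | 3-(3,4,5-trimethoxyphenyl)propanoic acid | COc1cc(CCC(=O)O)cc(OC)c1OC
F3 | step 3 | (S)-4-isopropyl-3-[3-(3,4,5-trimethoxyphenyl)propanoyl]oxazolidin-2-one | COc1cc(CCC(=O)N2[C@@H](C(C)C)COC2=O)cc(OC)c1OC
F4 | step 3 | (4S,4'S)-3,3'-[(2R,3R)-2,3-bis(3,4,5-trimethoxybenzyl)succinyl]bis(4-isopropyloxazolidin-2-one) | COc1cc(C[C@@H](C(=O)N2[C@@H](C(C)C)COC2=O)[C@@H](Cc2cc(OC)c(OC)c(OC)c2)C(=O)N2[C@@H](C(C)C)COC2=O)cc(OC)c1OC
F5 | step 1 | dimethyl (2R,3R)-2,3-dimethylsuccinate | C[C@@H](C(=O)OC)[C@@H](C)C(=O)OC
F6 | step 4 | dimethyl (2R,3R)-2,3-bis(3,4,5-trimethoxybenzyl)succinate | COC(=O)[C@H](Cc1cc(OC)c(OC)c(OC)c1)[C@@H](Cc1cc(OC)c(OC)c(OC)c1)C(=O)OC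
F7 | step 5 | (2R,3R)-2,3-bis(3,4,5-trimethoxybenzyl)succinic acid | COc1cc(C[C@@H](C(=O)O)[C@@H](Cc2cc(OC)c(OC)c(OC)c2)C(=O)O)cc(OC)c1OC
F8 | step 6 | (3R,4R)-3,4-bis(3,4,5-trimethoxybenzyl)oxolane-2,5-dione | COc1cc(C[C@H]2C(=O)OC(=O)[C@@H]2Cc2cc(OC)c(OC)c(OC)c2)cc(OC)c1OC
A1 | alternative 1 | bis[(3,4,5-trimethoxyphenyl)(trimethylsilyl)methyl] sulfoxide (mixture of stereoisomers) | COc1cc(C([Si](C)(C)C)S(=O)C([Si](C)(C)C)c2cc(OC)c(OC)c(OC)c2)cc(OC)c1OC
A2 | alternative 1 | di-(−)-menthyl fumarate | O=C(/C=C/C(=O)O[C@@H]1C[C@H](C)CC[C@H]1C(C)C)O[C@@H]1C[C@H](C)CC[C@H]1C(C)C
A3 | alternative 1 | di-(−)-menthyl (3R,4R)-2,5-bis(3,4,5-trimethoxyphenyl)thiolane-3,4-dicarboxylate (configuration at C2 and C5 open) | O=C(O[C@@H]1C[C@H](C)CC[C@H]1C(C)C)[C@@H]1C(c2cc(OC)c(OC)c(OC)c2)SC(c2cc(OC)c(OC)c(OC)c2)[C@H]1C(=O)O[C@@H]1C[C@H](C)CC[C@H]1C(C)C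
A4 | alternative 2 | methyl (1S,5R)-2-oxo-3-oxabicyclo[3.1.0]hexane-1-carboxylate | COC(=O)[C@]12C[C@H]1COC2=O
A5 | alternative 2 | 3,4,5-trimethoxyphenylmagnesium bromide | COc1cc([Mg]Br)cc(OC)c1OC
A6 | alternative 2 | 3,4,5-trimethoxybenzyl bromide | COc1cc(CBr)cc(OC)c1OC
A7 | alternative 2 | methyl (3R,4R)-2-oxo-3,4-bis(3,4,5-trimethoxybenzyl)oxolane-3-carboxylate | COC(=O)[C@@]1(Cc2cc(OC)c(OC)c(OC)c2)[C@@H](Cc2cc(OC)c(OC)c(OC)c2)COC1=O
A8 | alternative 3 | (E)-1,4-bis(3,4,5-trimethoxyphenyl)but-2-ene | COc1cc(C/C=C/Cc2cc(OC)c(OC)c(OC)c2)cc(OC)c1OC
A9 | alternative 3 | dimethyl (2R,3R)-2,3-bis(3,4,5-trimethoxybenzyl)succinate | COC(=O)[C@H](Cc1cc(OC)c(OC)c(OC)c1)[C@@H](Cc1cc(OC)c(OC)c(OC)c1)C(=O)OC
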